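We watch the dormant form.

| setting | summer | spring | south-west | north-east |
|---|---|---|---|---|
| electrophile | 0.14 M | 0.14 M | 0.14 M | 0.14 M |
| nucleophile | 0.133 M | 0.133 M | 0.133 M | 0.133 M |
| free base | 0.094 M | 0.21 M | 0.140 M | 0.140 M |
| temperature | 78 °C | 94 °C |  |  |
| remark | run made earlier | run made earlier | at 100 °C until 15 h, from then on at 70 °C | at 70 °C throughout |
| time |  |  | 50 h | 50 h |

| run | time / h | target / % | electrophile / % |
|---|---|---|---|
| summer | 8.00 | 4.1 | 94.4 |
| summer | 20.0 | 8.8 | 86.6 |
| summer | 40.0 | 15.3 | 75.4 |
| summer | 96.0 | 25.9 | 54.9 |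
| spring | 4.00 | 7.9 | 85.4 |
| spring | 10.0 | 17.2 | 70.0 |
| spring | 20.0 | 26.1 | 52.6 |
| spring | 30.0 | 30.0 | 39.5 |

(standard deviation of a reading: 0.5 percentage points)

- which one finishes higher in amount of target, in percent of the electrophile charged ("neither" within 2 percentage points) (south-west / north-east / neither)
- amount of target at the end, in percent of the electrophile charged, south-west
- amount of target at the end, in percent of the electrophile charged, north-east

Both runs charged the same electrophile and nucleophile as the new flasks. Electrophile lost minus target formed is dormant form: 19.2% in summer at 96.0 h, 30.5% in spring at 30.0 h. Dividing each by its time and by the mean of the electrophile's first and last amounts gives a first-order parking constant k, 0.00258 h⁻¹ in summer and 0.0146 h⁻¹ in spring. Extended exponentially in temperature, k becomes 0.0279 h⁻¹ at 100 °C and 0.00109 h⁻¹ at 70 °C.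

We reckon with two times: the time held, and the parking time 1/k. South-west collects 0.456, spring collected 0.437: time held over parking time, summed stage by stage, is the dose.

Do like doses give like target? Spring at 20.0 h, dose 0.292, read 26.1%; summer at 96.0 h, dose 0.248, read 25.9%, with temperature and free base both different and the doses a factor 1.18 apart, so the match is rough. As a rough estimate we read south-west off spring's last reading, about 30.0%, and north-east, dose 0.0543, off summer at 20.0 h, dose 0.0516, about 8.8%, which puts south-west higher.

The forecast says south-west, 29.5% against 9.5%, holding that the gap “keeps growing first-order, with no visible return”. Our south-west stands higher than the forecast's, our north-east lower than the forecast's.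

South-west finishes higher, 30.3% against 9.27% in north-east.

    electrophile ⇌ dormant form (K = 16.0, k = 4.90 × 10⁻⁴ min⁻¹, Ea = 116 kJ mol⁻¹, ΔH = 16.0 kJ mol⁻¹)
    nucleophile + acid set free ⇌ protonated nucleophile, settled at all times (K = 830 L mol⁻¹, ΔH = −46.0 kJ mol⁻¹)
    acid set free + free base ⇌ salt of the base (K = 8.50 L mol⁻¹, k = 0.0580 L mol⁻¹ min⁻¹, Ea = 80.0 kJ mol⁻¹, ΔH = −29.0 kJ mol⁻¹)
    electrophile + nucleophile → acid set free + target (k = 0.00570 L mol⁻¹ min⁻¹, Ea = 107 kJ mol⁻¹)
    (constants at 100 °C)

South-west's dormant form stood at 29.8% at 50.0 h. North-east, left for 500 h, reckons to a dose of 0.543, larger than south-west's 0.456, and there holds dormant form 31.0% and target 35.3%.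

All runs are calculated for an exercise; scatter was added.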